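Both labdane halves come from one decalin building block traced to (R)-carvone: the carvone ring is ring B, its isopropenyl group becomes C4 with C18 and C19, and ring A is closed last at C3–C4. The key step is an intramolecular ester enolate alkylation on a monocyclic cyclohexenyl triflate: the C4 enolate on C5 displaces chloride from the three-carbon chain on C10, closing ring A and setting the C4 quaternary centre (axial C19 methyl, equatorial C18 carboxyl) by allylic strain against C5–H. The derived C11 trifluoroborate is coupled twice, around an enantioselective Diels–Alder reaction of the 12E,14-diene with acrolein that builds the central cyclohexene.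

Key step: step 7

Remark on numbering: labdane numbering is used for the decalin carbons, also in monocyclic precursors (C17 on C8, C11 on C9, C18 = equatorial 4α carbon, C19 = axial 4β methyl, C20 = methyl on C10).
Remark on step 18: the sense of induction is assigned from the accepted iminium model of the imidazolidinone catalyst (E-iminium ion, benzyl group shielding one face); with the opposite sense the enantiomeric catalyst would be used.

Step 1
Reactants: 1 (R)-(−)-carvone
Product: 2 (5R)-6-methylcarvone (C6 epimers)
Conditions: LDA, THF, −78 °C; MeI, −78 → 0 °C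
Reagents that add atoms: iodomethane, CI
Why: Kinetic α′-deprotonation and C-methylation of the lithium enolate is a standard ketone enolate alkylation; the new C6 centre need not be controlled because it is enolised again in step 2.

Step 2
Reactants: 2 (5R)-6-methylcarvone; 3 1-chloro-3-iodopropane
Product: 4 (5S,6S)-6-(3-chloropropyl)-2,6-dimethyl-5-(prop-1-en-2-yl)cyclohex-2-en-1-one
Conditions: LDA, THF, −78 °C; 3, DMPU, −78 → 0 °C
Reagents that add atoms: none
Why: Enolate alkylation at the iodide end of 3; the electrophile should enter anti to the pseudoaxial isopropenyl group, which sets the quaternary carbon (future C10) with the chain trans and the methyl cis to isopropenyl.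

Step 3
Reactants: 4 chloropropyl enone
Product: 6 (5S,6S)-6-(3-chloropropyl)-2,6-dimethyl-5-(prop-1-en-2-yl)cyclohex-1-en-1-yl trifluoromethanesulfonate, via lithium enolate 5 (not isolated)
Conditions: L-Selectride, THF, −78 °C; PhNTf2, −78 → 0 °C
Reagents that add atoms: N-phenylbis(trifluoromethanesulfonimide), O=S(=O)(N(c1ccccc1)S(=O)(=O)C(F)(F)F)C(F)(F)F
Why: Conjugate hydride addition to the enone, whose carbonyl is shielded by the adjacent quaternary carbon, gives the regiodefined enolate, and O-sulfonylation (reductive enol triflation) masks the ketone as the enol triflate that later carries C11.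

Step 4
Reactants: 6 enol triflate
Product: 8 (5S,6S)-6-(3-chloropropyl)-5-(1-hydroxypropan-2-yl)-2,6-dimethylcyclohex-1-en-1-yl trifluoromethanesulfonate (side-chain epimers), via alkyl-9-BBN borane 7 (not isolated)
Conditions: 9-BBN, THF, 0 → 23 °C; H2O2, aq. NaOAc, 0 °C
Reagents that add atoms: hydrogen peroxide, OO
Why: Anti-Markovnikov hydroboration–oxidation of the 1,1-disubstituted alkene; the electron-poor tetrasubstituted enol triflate should be inert to 9-BBN, and the side-chain centre, formed as a mixture, is erased in step 7.

Step 5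
Reactants: 8 primary alcohol
Product: 9 2-[(1S,2S)-2-(3-chloropropyl)-2,4-dimethyl-3-(trifluoromethylsulfonyloxy)cyclohex-3-en-1-yl]propanoic acid (epimers at C2 of the acid)
Conditions: TEMPO (cat.), PhI(OAc)2, MeCN–H2O, 23 °C
Reagents that add atoms: water, O
Why: Oxoammonium oxidation of the primary alcohol through the aldehyde hydrate to the acid, under conditions that leave enol triflate and alkyl chloride untouched.

Step 6
Reactants: 9 carboxylic acid
Product: 10 methyl ester of 9 (epimers at C2 of the ester)
Conditions: MeI, K2CO3, DMF, 23 °C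
Reagents that add atoms: iodomethane, CI
Why: Carboxylate O-alkylation; intermolecular methylation should outrun attack on the internal chloride, which would need an eight-membered lactone.

Step 7
Reactants: 10 methyl ester
Product: 12 trans-decalin enol triflate ester [C18 methyl ester 4α; C19 methyl 4β; 5α-H; C20 methyl 10β; C8(CH3)=C9(OTf)], via potassium ester enolate 11 (not isolated)
Conditions: KHMDS, THF–DMPU, −78 → 23 °C
Reagents that add atoms: none
Why: KHMDS converts the ester into potassium enolate 11, whose α-carbon (C4) displaces the primary chloride at C3 in an intramolecular SN2 reaction; the closest known reaction type is the intramolecular ester enolate alkylation through an H-eclipsed transition state. Ring A closes in the 6-exo-tet mode through a chair in which the chain on C10 and the enolate-bearing carbon on C5 are both equatorial on ring B, an arrangement fixed by the trans relation set in step 2. The new quaternary stereocentre C4 is controlled by allylic 1,3-strain: C5–H eclipses the enolate C=C(OK)OMe unit, so the carboxyl carbon should end equatorial (4α, C18) and the methyl axial (4β, C19), whereas the other rotamer would press the enolate oxygen against the quaternary C10. The step needs C- over O-alkylation, secured by a six- against an eight-membered ring, and survival of the enol triflate, which has no vinylic hydrogen and meets only about one equivalent of hindered amide base at low temperature. Both side-chain epimers of 10 converge on the same enolate.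

Step 8
Reactants: 12 enol triflate ester
Product: 13 dimethyl diester [as 12 but CO2Me (C11) on C9 in place of OTf]
Conditions: Pd(OAc)2, dppp, CO (1 atm), Et3N, MeOH–DMF, 60 °C
Reagents that add atoms: carbon monoxide, [C-]#[O+]; methanol, CO
Why: Pd-catalysed alkoxycarbonylation of the enol triflate (oxidative addition, CO insertion, methanolysis) installs C11 as a conjugated ester; the quaternary C18 ester is a spectator.

Step 9
Reactants: 13 conjugated diester
Product: 15 dimethyl 8(17)-ene diester [exocyclic C8=C17; C11 ester 9β; 9α-H], via lithium dienolate 14 (not isolated)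
Conditions: LDA, THF–HMPA, −78 °C; AcOH, −78 °C
Reagents that add atoms: none
Why: Deconjugative protonation: LDA should remove a proton from the C17 methyl, which is syn to the C11 ester carbonyl, and kinetic α-protonation of the dienolate from the face opposite the C20 methyl sets C9 (9α-H); the C18 ester has no α-hydrogen.

Step 10
Reactants: 15 deconjugated diester
Product: 16 diol (11-OH and 18-OH; the 4α-hydroxymethyl analogue of albicanol)
Conditions: LiAlH4, Et2O, 0 → 23 °C
Reagents that add atoms: none
Why: Hydride reduction of both esters to primary alcohols without moving the β,γ-double bond or touching C9.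

Step 11
Reactants: 16 diol
Product: 17 11-iodo-18-ol
Conditions: PPh3, I2, imidazole, toluene, 23 → 60 °C
Reagents that add atoms: iodine, II
Why: Garegg–Samuelsson iodination; only the C11 alkoxyphosphonium salt can be displaced, since SN2 attack at the neopentyl C18 carbon is blocked and its phosphonium salt should revert to the alcohol on work-up.

Step 12
Reactants: 17 iodo alcohol
Product: 18 11-iodo-18-(tert-butyldimethylsilyloxy) decalin
Conditions: TBSOTf, 2,6-lutidine, CH2Cl2, −78 → 0 °C
Reagents that add atoms: tert-butyldimethylsilyl trifluoromethanesulfonate, CC(C)(C)[Si](C)(C)OS(=O)(=O)C(F)(F)F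
Why: Silylation of the hindered neopentyl alcohol with the silyl triflate protects it for the organolithium step; the primary iodide is inert under these conditions.

Step 13
Reactants: 18 silyl-protected iodide
Product: 21 potassium trifluoroborate of the decalin (C11–BF3K in place of C11–I; common coupling partner), via alkyllithium 19 (not isolated), via lithium trimethoxyborate 20 (not isolated)
Conditions: t-BuLi (2.1 equiv), Et2O–pentane, −78 °C; B(OMe)3, −78 → 23 °C; aq. KHF2, MeOH, 0 °C, short contact
Reagents that add atoms: trimethyl borate, COB(OC)OC; potassium hydrogen difluoride, [K+].[F-].F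
Why: Iodine–lithium exchange, borylation of the alkyllithium and fluorination with KHF2 give a crystalline, storable potassium alkyltrifluoroborate, so that one batch serves both couplings; the anionic sequence avoids a C11 radical that could rearrange through the homoallylic 8(17)-alkene, and the hindered neopentyl silyl ether should survive the brief KHF2 treatment.

Step 14
Reactants: 22 prop-2-yn-1-ol
Product: 24 (E)-3-iodo-2-methylprop-2-en-1-ol, via alkenylalane 23 (not isolated)
Conditions: Me3Al, Cp2ZrCl2 (cat.), CH2Cl2, 0 → 23 °C; I2, THF, −30 °C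
Reagents that add atoms: trimethylaluminium, C[Al](C)C; iodine, II
Why: Zr-catalysed carboalumination (Negishi) adds methyl and aluminium syn across the alkyne with aluminium at the terminus, and iodinolysis with retention gives the (E)-iodide.

Step 15
Reactants: 24 iodo allylic alcohol
Product: 25 (E)-3-iodo-2-methylprop-2-enal
Conditions: MnO2, CH2Cl2, 23 °C
Reagents that add atoms: none
Why: Selective oxidation of the allylic alcohol to the enal without touching the C–I bond or the alkene geometry.

Step 16
Reactants: 25 iodo enal
Product: 26 (E)-1-iodo-2-methylbuta-1,3-diene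
Conditions: Ph3PCH3Br, n-BuLi, THF, 0 °C; 25, −78 → 23 °C
Reagents that add atoms: methyltriphenylphosphonium bromide, C[P+](c1ccccc1)(c1ccccc1)c1ccccc1.[Br-]
Why: Wittig methylenation of the aldehyde gives the dienyl iodide and leaves the trisubstituted (E)-alkene unchanged.

Step 17
Reactants: 21 potassium trifluoroborate; 26 dienyl iodide
Product: 27 18-(tert-butyldimethylsilyloxy)labda-8(17),12E,14-triene
Conditions: PdCl2(dppf)·CH2Cl2 (cat.), Cs2CO3, toluene–H2O, 80 °C, sealed vessel
Reagents that add atoms: none
Why: B-alkyl Suzuki–Miyaura coupling of a primary potassium alkyltrifluoroborate with an alkenyl halide: slow hydrolysis releases the boronic acid, and transmetalation and reductive elimination join C11 to C12 with retention of the (E)-geometry, the bidentate dppf ligand suppressing β-hydride elimination.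

Step 18
Reactants: 27 silyl-protected triene; 28 acrolein
Product: 29 (1S,2S)-3-methyl-2-(decalinylmethyl)cyclohex-3-ene-1-carbaldehyde (cis; decalinyl = the C9 unit of 18)
Conditions: (5R)-5-benzyl-2,2,3-trimethylimidazolidin-4-one·HCl (20 mol%), MeCN–THF–H2O, 23 °C
Reagents that add atoms: none
Why: Iminium-catalysed Diels–Alder reaction in which the benzyl group of the catalyst shields one face of the (E)-iminium ion of acrolein, the terminal alkyl group of the diene should direct the formyl-bearing carbon to C12 ("ortho" preference, as with 1-vinylcycloalkenes), and endo addition to the (E)-diene sets the two new stereocentres cis.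

Step 19
Reactants: 29 aldehyde
Product: 30 terminal alkyne (CHO of 29 replaced by C≡CH; same configuration)
Conditions: TMSCHN2, n-BuLi, THF, −78 °C; 29, −78 → 23 °C
Reagents that add atoms: trimethylsilyldiazomethane, C[Si](C)(C)C=[N+]=[N-]
Why: Colvin homologation (addition of the lithiated diazo compound, Peterson-type elimination, 1,2-hydrogen shift of the alkylidene carbene) makes the alkyne at low temperature, so the cis α-stereocentre should not epimerise.

Step 20
Reactants: 30 alkyne
Product: 32 (E)-vinyl iodide [ring–C(CH3)=CH–I], via alkenylalane 31 (not isolated)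
Conditions: Me3Al, Cp2ZrCl2, CH2Cl2, −20 → 23 °C; I2, THF, −30 °C
Reagents that add atoms: trimethylaluminium, C[Al](C)C; iodine, II
Why: Negishi carboalumination places methyl on the internal and aluminium on the terminal alkyne carbon in a syn fashion, and iodinolysis gives the (E)-iodide; the isolated 1,1-di- and trisubstituted alkenes should not react.

Step 21
Reactants: 21 potassium trifluoroborate; 32 vinyl iodide
Product: 33 bis(tert-butyldimethylsilyl) ether of the target
Conditions: PdCl2(dppf)·CH2Cl2 (cat.), Cs2CO3, toluene–H2O, 80 °C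
Reagents that add atoms: none
Why: A second B-alkyl Suzuki–Miyaura coupling of the same trifluoroborate forms the C11–C12 bond of the other half with retention of the (12E)-geometry.

Step 22
Reactants: 33 bis-silyl ether
Product: 34 target CNP0194625.1
Conditions: TBAF, THF, 23 → 50 °C
Reagents that add atoms: none
Why: Fluoride cleaves both neopentyl silyl ethers to release the diol.

Compound list
1 | (R)-(−)-carvone | CC1=CC[C@H](CC1=O)C(C)=C | starting material
2 | (5R)-6-methylcarvone, (5R,6RS)-2,6-dimethyl-5-(prop-1-en-2-yl)cyclohex-2-en-1-one | CC1=CC[C@@H](C(C)=C)C(C)C1=O | intermediate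
3 | 1-chloro-3-iodopropane | ClCCCI | starting material
4 | (5S,6S)-6-(3-chloropropyl)-2,6-dimethyl-5-(prop-1-en-2-yl)cyclohex-2-en-1-one (chain trans, methyl cis to isopropenyl) | CC1=CC[C@@H](C(C)=C)[C@](C)(CCCCl)C1=O | intermediate
5 | lithium (5S,6S)-6-(3-chloropropyl)-2,6-dimethyl-5-(prop-1-en-2-yl)cyclohex-1-en-1-olate (not isolated) | CC1=C([O-])[C@@](C)(CCCCl)[C@H](C(C)=C)CC1.[Li+] | intermediate
6 | (5S,6S)-6-(3-chloropropyl)-2,6-dimethyl-5-(prop-1-en-2-yl)cyclohex-1-en-1-yl trifluoromethanesulfonate | CC1=C(OS(=O)(=O)C(F)(F)F)[C@@](C)(CCCCl)[C@H](C(C)=C)CC1 | intermediate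
7 | B-alkyl-9-BBN adduct of 6 at the isopropenyl CH2 (not isolated) | CC1=C(OS(=O)(=O)C(F)(F)F)[C@@](C)(CCCCl)[C@H](C(C)CB2C3CCCC2CCC3)CC1 | intermediate
8 | (5S,6S)-6-(3-chloropropyl)-5-(1-hydroxypropan-2-yl)-2,6-dimethylcyclohex-1-en-1-yl trifluoromethanesulfonate (side-chain epimers) | CC1=C(OS(=O)(=O)C(F)(F)F)[C@@](C)(CCCCl)[C@H](C(C)CO)CC1 | intermediate
9 | 2-[(1S,2S)-2-(3-chloropropyl)-2,4-dimethyl-3-(trifluoromethylsulfonyloxy)cyclohex-3-en-1-yl]propanoic acid (epimers at C2) | CC1=C(OS(=O)(=O)C(F)(F)F)[C@@](C)(CCCCl)[C@H](C(C)C(=O)O)CC1 | intermediate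
10 | methyl ester of 9 | CC1=C(OS(=O)(=O)C(F)(F)F)[C@@](C)(CCCCl)[C@H](C(C)C(=O)OC)CC1 | intermediate
11 | potassium ester enolate of 10 (not isolated) | CC1=C(OS(=O)(=O)C(F)(F)F)[C@@](C)(CCCCl)[C@H](C(C)=C([O-])OC)CC1.[K+] | intermediate
12 | trans-decalin enol triflate ester: C18 methyl ester 4α, C19 methyl 4β, 5α-H, C20 methyl 10β, C8(CH3)=C9(OTf) | CC1=C(OS(=O)(=O)C(F)(F)F)[C@@]2(C)CCC[C@@](C)(C(=O)OC)[C@@H]2CC1 | intermediate
13 | dimethyl diester: as 12 but CO2Me (C11) on C9, Δ8(9) | CC1=C(C(=O)OC)[C@@]2(C)CCC[C@@](C)(C(=O)OC)[C@@H]2CC1 | intermediate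
14 | lithium dienolate of 13: exocyclic C8=C17, C9=C11(OLi)OMe (not isolated) | C=C1CC[C@H]2[C@](C)(C(=O)OC)CCC[C@]2(C)C1=C([O-])OC.[Li+] | intermediate
15 | dimethyl 8(17)-ene diester: 9β-CO2Me (9α-H), 4α-CO2Me | C=C1CC[C@H]2[C@](C)(C(=O)OC)CCC[C@]2(C)[C@H]1C(=O)OC | intermediate
16 | diol: 9β-CH2OH (C11), 4α-CH2OH (C18), 8(17)-ene | C=C1CC[C@H]2[C@](C)(CO)CCC[C@]2(C)[C@H]1CO | intermediate
17 | 11-iodo-18-ol | C=C1CC[C@H]2[C@](C)(CO)CCC[C@]2(C)[C@H]1CI | intermediate
18 | 11-iodo-18-(tert-butyldimethylsilyloxy) decalin | C=C1CC[C@H]2[C@](C)(CO[Si](C)(C)C(C)(C)C)CCC[C@]2(C)[C@H]1CI | intermediate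
19 | C11-lithio derivative of 18 (not isolated) | C=C1CC[C@H]2[C@](C)(CO[Si](C)(C)C(C)(C)C)CCC[C@]2(C)[C@H]1C[Li] | intermediate
20 | lithium alkyl(trimethoxy)borate from 19 (not isolated) | C=C1CC[C@H]2[C@](C)(CO[Si](C)(C)C(C)(C)C)CCC[C@]2(C)[C@H]1C[B-](OC)(OC)OC.[Li+] | intermediate
21 | potassium trifluoroborate: C11–BF3K analogue of 18 (common coupling partner) | C=C1CC[C@H]2[C@](C)(CO[Si](C)(C)C(C)(C)C)CCC[C@]2(C)[C@H]1C[B-](F)(F)F.[K+] | intermediate
22 | prop-2-yn-1-ol | C#CCO | starting material
23 | (E)-alkenylalane, dimethylaluminium alkoxide of the carboalumination product (not isolated) | C[Al](C)OC/C(C)=C/[Al](C)C | intermediate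
24 | (E)-3-iodo-2-methylprop-2-en-1-ol | OC/C(C)=C/I | intermediate
25 | (E)-3-iodo-2-methylprop-2-enal | O=C/C(C)=C/I | intermediate
26 | (E)-1-iodo-2-methylbuta-1,3-diene | C=C/C(C)=C/I | intermediate
27 | 18-(tert-butyldimethylsilyloxy)labda-8(17),12E,14-triene | C=C/C(C)=C/C[C@H]1C(=C)CC[C@H]2[C@](C)(CO[Si](C)(C)C(C)(C)C)CCC[C@]12C | intermediate
28 | acrolein | C=CC=O | starting material
29 | (1S,2S)-3-methyl-2-(decalinylmethyl)cyclohex-3-ene-1-carbaldehyde, cis | O=C[C@H]1CCC=C(C)[C@H]1C[C@H]1C(=C)CC[C@H]2[C@](C)(CO[Si](C)(C)C(C)(C)C)CCC[C@]12C | intermediate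
30 | terminal alkyne from 29 | C#C[C@H]1CCC=C(C)[C@H]1C[C@H]1C(=C)CC[C@H]2[C@](C)(CO[Si](C)(C)C(C)(C)C)CCC[C@]12C | intermediate
31 | (E)-alkenyl(dimethyl)alane from 30 (not isolated) | C[Al](C)/C=C(\C)[C@H]1CCC=C(C)[C@H]1C[C@H]1C(=C)CC[C@H]2[C@](C)(CO[Si](C)(C)C(C)(C)C)CCC[C@]12C | intermediate
32 | (E)-vinyl iodide, ring–C(CH3)=CH–I | I/C=C(\C)[C@H]1CCC=C(C)[C@H]1C[C@H]1C(=C)CC[C@H]2[C@](C)(CO[Si](C)(C)C(C)(C)C)CCC[C@]12C | intermediate
33 | bis(tert-butyldimethylsilyl) ether of the target | C=C1CC[C@H]2[C@](C)(CO[Si](C)(C)C(C)(C)C)CCC[C@]2(C)[C@H]1C/C=C(\C)[C@H]1CCC=C(C)[C@H]1C[C@H]1C(=C)CC[C@H]2[C@](C)(CO[Si](C)(C)C(C)(C)C)CCC[C@]12C | intermediate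
34 | CNP0194625.1 | C=C1CC[C@H]2[C@](C)(CO)CCC[C@]2(C)[C@H]1C/C=C(\C)[C@H]1CCC=C(C)[C@H]1C[C@H]1C(=C)CC[C@H]2[C@](C)(CO)CCC[C@]12C | target

Total step count: 22. Longest linear sequence: 19 steps (steps 1–13 and 17–22); steps 14–16 are a side branch.

Steps most likely to fail

Step 18. The two diene substituents direct in opposite senses (terminal alkyl "ortho", 2-methyl "para"), so regiochemical leakage is the main danger; endo and facial control may also be incomplete, and the cis aldehyde may epimerise through its enamine. The fallback uses a 2-silyloxy diene in which the oxygen substituent and the terminal alkyl group direct the same way. It sets out from trifluoroborate 21. But-3-yn-2-ol would be carboaluminated and iodinated to (E)-4-iodo-3-methylbut-3-en-2-ol F1 and oxidised with MnO2 to (E)-4-iodo-3-methylbut-3-en-2-one F2. Trifluoroborate 21 would be coupled with F2 under the Pd conditions of step 17 to the (E)-enone F3. LDA and TESCl would give the 2-triethylsilyloxy diene F4. A Diels–Alder reaction with 2,2,2-trifluoroethyl acrylate under a chiral oxazaborolidinium catalyst should give the cis cycloadduct F5. CsF and PhNTf2 would convert its silyl enol ether into the enol triflate F6, and Pd(OAc)2, PPh3, HCO2H and Bu3N would reduce this to the trisubstituted alkene ester F7. DIBAL-H at −78 °C would then give aldehyde 29, where the route is rejoined.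

Step 7. The enol triflate may be lost, or chloride displacement may be slow enough for elimination to compete, under the basic conditions; facial selectivity at C4 may also erode. The fallback carries the ring-B carbonyl as a ketone and masks it in the flask as its own enolate. It sets out from enone 4. L-Selectride followed by an aqueous quench would give the saturated ketone F8. 9-BBN then H2O2 would give the hydroxy ketone F9; any over-reduced carbinol is returned to the ketone in the next step. Jones oxidation would give the keto acid F10, and MeI with K2CO3 the keto ester F11. KHMDS (2.2 equiv) would form the ketone enolate, possible only towards C8, and then the ester enolate, which closes ring A as in step 7. PhNTf2 would then trap the ketone enolate to give 12, where the route is rejoined.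

Step 9. γ-Deprotonation may occur at C7 instead of C17 (giving the endocyclic Δ7 isomer), and protonation may reconjugate the ester or take the wrong face at C9. The fallback is a photochemical deconjugation: irradiation of 13 at 254 nm in Et2O with catalytic 1,2-dimethylimidazole. Photoenolisation by a 1,5-hydrogen shift can only take a hydrogen from C17, the γ-carbon cis to the ester, and ketonisation of the dienol should give 15 directly. It sets out from 13, returns at 15 and makes no new compound.

Further compounds
F1 | step 18 | (E)-4-iodo-3-methylbut-3-en-2-ol | CC(O)/C(C)=C/I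
F2 | step 18 | (E)-4-iodo-3-methylbut-3-en-2-one | CC(=O)/C(C)=C/I
F3 | step 18 | (E)-enone, D–CH2–CH=C(CH3)–C(=O)CH3 (D = C9 of the silyl-protected decalin) | CC(=O)/C(C)=C/C[C@H]1C(=C)CC[C@H]2[C@](C)(CO[Si](C)(C)C(C)(C)C)CCC[C@]12C
F4 | step 18 | 2-(triethylsilyloxy) diene from F3 | C=C(O[Si](CC)(CC)CC)/C(C)=C/C[C@H]1C(=C)CC[C@H]2[C@](C)(CO[Si](C)(C)C(C)(C)C)CCC[C@]12C
F5 | step 18 | cis cycloadduct, 2,2,2-trifluoroethyl ester carrying the ring silyl enol ether | O=C(OCC(F)(F)F)[C@H]1CCC(O[Si](CC)(CC)CC)=C(C)[C@H]1C[C@H]1C(=C)CC[C@H]2[C@](C)(CO[Si](C)(C)C(C)(C)C)CCC[C@]12C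
F6 | step 18 | enol triflate from F5 | O=C(OCC(F)(F)F)[C@H]1CCC(OS(=O)(=O)C(F)(F)F)=C(C)[C@H]1C[C@H]1C(=C)CC[C@H]2[C@](C)(CO[Si](C)(C)C(C)(C)C)CCC[C@]12C
F7 | step 18 | 2,2,2-trifluoroethyl ester carrying the trisubstituted ring alkene | O=C(OCC(F)(F)F)[C@H]1CCC=C(C)[C@H]1C[C@H]1C(=C)CC[C@H]2[C@](C)(CO[Si](C)(C)C(C)(C)C)CCC[C@]12C
F8 | step 7 | saturated ketone, 2,3-dihydro-4 (C2 epimers) | CC1CC[C@@H](C(C)=C)[C@](C)(CCCCl)C1=O
F9 | step 7 | hydroxy ketone | CC1CC[C@@H](C(C)CO)[C@](C)(CCCCl)C1=O
F10 | step 7 | keto acid | CC1CC[C@@H](C(C)C(=O)O)[C@](C)(CCCCl)C1=O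
F11 | step 7 | keto methyl ester | CC1CC[C@@H](C(C)C(=O)OC)[C@](C)(CCCCl)C1=O
F0 | step 9 | none | none
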